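**Plan**

1. Retrosynthesis: the Ca–Cb bond of the two-carbon link is cut (olefination, then saturation) into a decalin sulfone and a 1,2-dioxane aldehyde (Ca sits on decalin C2, Cb on dioxane C3′; naphthalene numbering for the decalin). In the decalin, C1=CH2, C2–Ca and C3–H are cut back to a 2,3-dimethyl enone.
2. Ring B of that enone holds C2 and C3, two adjacent methyl-bearing carbons between C1 and C4. This is a but-2-yne unit inserted into the C1–C4 bond of a cis-fused cyclobutanone, itself the [2+2] adduct of dichloroketene and 1-methylcyclohexa-1,3-diene.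
3. Forward order: ring A (diene), cyclobutane, ring B (nickel-catalysed alkyne insertion), C1 carbinol carrying a silicon tether and a latent methylene, C2 (radical cyclisation), C3 (directed hydrogenation), sulfone; then union with the dioxane aldehyde, diimide, Peterson elimination.
4. The dioxane comes from geranyl acetate: anti-crotylboration, Sharpless epoxidation, perhydrolysis of the epoxide, ring closure by intramolecular peroxide alkylation.
5. Stereochemistry: C4a/C8a from the suprafacial ketene cycloaddition (single enantiomer by enzymatic resolution). The C1 oxygen, put on the α face by convex-face addition, relays to C2 (tether) and C3 (hydroxyl direction). C3′ comes from the Sharpless epoxide (inversion), C6′/Cα from the crotylboration (inversion at C6′ on closure).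

Key step: step 6

Remark: the ring-A methyl on C6 requires 1-methylcyclohexa-1,3-diene, so the enone used is 3-methylcyclohex-2-en-1-one; the 2-methyl isomer would misplace the methyl group.
Remark: β is the face of ring B carrying H-4a and H-8a, α the face of C5 and C8; dioxane atoms are C3′ (quaternary) to C6′; Cα is the propanoate α-carbon.
Remark: proton or hydride delivery to C3 and alkylation at C2 of the enone are expected from the convex β face, which would misplace both groups; C2 and C3 are therefore set from the α-face C1 oxygen.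
Assumption: a ketoreductase that reduces the (1S,6R)-cyclobutanone selectively is available from a commercial screening panel.

**Route**

Step 1
Reactants: 1 3-methylcyclohex-2-en-1-one
Product: 2 3-methylcyclohex-2-en-1-one p-toluenesulfonylhydrazone
Conditions: TsNHNH2, MeOH, cat. HCl, rt
Reagents that add atoms: p-toluenesulfonyl hydrazide, Cc1ccc(cc1)S(=O)(=O)NN
Why: Acid-catalysed hydrazone condensation of the enone carbonyl is routine and prepares the Shapiro reaction.

Step 2
Reactants: 2 3-methylcyclohex-2-en-1-one p-toluenesulfonylhydrazone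
Product: 4 1-methylcyclohexa-1,3-diene, via dienyllithium 3 (not isolated)
Conditions: MeLi (2.2 equiv), Et2O, 0 °C → rt; H2O
Reagents that add atoms: none
Why: Shapiro reaction: α′-deprotonation of the hydrazone anion, loss of sulfinate and N2, and protonation of the vinyllithium put the new double bond next to the retained one, giving the 1-methyl-1,3-diene.

Step 3
Reactants: 4 1-methylcyclohexa-1,3-diene; 5 trichloroacetyl chloride
Product: 7 rac-cis-8,8-dichloro-3-methylbicyclo[4.2.0]oct-2-en-7-one, via dichloroketene 6 (not isolated)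
Conditions: Zn(Cu), POCl3, Et2O, 25–35 °C
Reagents that add atoms: none
Why: Thermal ketene–alkene [2+2] cycloaddition: the ketene adds suprafacially to the disubstituted double bond with its carbonyl carbon on the unsubstituted diene terminus (the developing allyl cation ends on the methyl-bearing carbon), which fixes the cis fusion and the regiochemistry.

Step 4
Reactants: 7 rac-cis-8,8-dichloro-3-methylbicyclo[4.2.0]oct-2-en-7-one
Product: 8 rac-cis-3-methylbicyclo[4.2.0]oct-2-en-7-one
Conditions: Zn, AcOH, 60 °C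
Reagents that add atoms: none
Why: Zinc dechlorination of α,α-dichlorocyclobutanones is standard and does not touch the fusion stereocentres.

Step 5
Reactants: 8 rac-cis-3-methylbicyclo[4.2.0]oct-2-en-7-one
Product: 9 (1R,6S)-3-methylbicyclo[4.2.0]oct-2-en-7-one
Conditions: ketoreductase (screening-panel hit), NADP+ (cat.), i-PrOH, phosphate buffer pH 7, 30 °C, stopped a little past half conversion
Reagents that add atoms: none
Why: Enzymatic kinetic resolution: the enzyme reduces the (1S,6R)-ketone to its alcohol, so the (1R,6S)-ketone should be recovered and separated by chromatography, as is established for fused cyclobutanones.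

Step 6
Reactants: 9 (1R,6S)-3-methylbicyclo[4.2.0]oct-2-en-7-one; 10 but-2-yne
Product: 11 (4aR,8aS)-2,3,6-trimethyl-4a,7,8,8a-tetrahydronaphthalen-1(4H)-one
Conditions: Ni(cod)2 (10 mol%), PCy3 (20 mol%), toluene, 100 °C, sealed tube
Reagents that add atoms: none
Why: Proposed new method: zerovalent nickel couples the ketone carbonyl and the alkyne by oxidative cyclisation to an oxanickelacyclopentene (forming C1–C2), β-carbon elimination opens the strained four-membered ring at the C1–CH2 bond to a seven-membered nickelacycle, and C–C reductive elimination forms C3–C4 and frees the catalyst. The closest known reaction is the nickel-catalysed intermolecular insertion of internal alkynes into 3-substituted cyclobutanones, which has not been shown on a ring-fused, α-substituted cyclobutanone. Ring B closes by reductive elimination from the seven-membered metallacycle, a formal [4+2] of the acyl–carbon σ-bond with the alkyne. No stereocentre is created: C4a and C8a come unchanged from the cycloadduct, because the C1–C8a bond is never broken and the neutral medium cannot epimerise the cis fusion. The selectivity required is cleavage of the C1–C4 (methylene) bond and not of the C1–C8a (ring-fusion methine) bond, and it should follow from the preference of nickel for the less hindered primary alkyl carbon in the β-carbon elimination. But-2-yne is symmetrical, so the alkyne raises no regiochemical question.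

Step 7
Reactants: 11 (4aR,8aS)-2,3,6-trimethyl-4a,7,8,8a-tetrahydronaphthalen-1(4H)-one
Product: 13 1α-{[(bromomethyl)dimethylsilyl]oxy}-2,3,6-trimethyl-1β-[(trimethylsilyl)methyl]-1,4,4a,7,8,8a-hexahydronaphthalene (4aβ-H,8aβ-H), via lithium alkoxide 12 (not isolated)
Conditions: Me3SiCH2Li, CeCl3, THF, −78 °C; then BrCH2SiMe2Cl, DMAP (cat.), −78 °C → rt
Reagents that add atoms: (trimethylsilyl)methyllithium, [Li]C[Si](C)(C)C; (bromomethyl)chlorodimethylsilane, C[Si](C)(Cl)CBr
Why: Organocerium 1,2-addition followed by O-silylation: the nucleophile should enter from the convex β face (anti to C8 and ring A), so the C1 oxygen lies on the α face as tether anchor and the CH2SiMe3 group is the latent exocyclic methylene.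

Step 8
Reactants: 13 the bromomethylsilyl ether
Product: 14 1α-{[(iodomethyl)dimethylsilyl]oxy}-2,3,6-trimethyl-1β-[(trimethylsilyl)methyl]-1,4,4a,7,8,8a-hexahydronaphthalene (4aβ-H,8aβ-H)
Conditions: NaI, acetone, rt, dark
Reagents that add atoms: sodium iodide, [Na+].[I-]
Why: Finkelstein exchange of the primary α-silyl bromide gives the iodide needed for an efficient atom-transfer chain.

Step 9
Reactants: 14 the iodomethylsilyl ether
Product: 16 tricyclic siloxane (five-membered C1–O–SiMe2–CH2–C2 ring on the α face; 2β,3,6-trimethyl; 1β-CH2SiMe3; C3=C4 and C5=C6 double bonds; 4aβ-H,8aβ-H), via tertiary iodide 15 (not isolated)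
Conditions: Bu3SnSnBu3 (10 mol%), hν, benzene, 80 °C; then DBU, rt
Reagents that add atoms: none
Why: Iodine atom-transfer radical cyclisation on a silicon tether (5-exo-trig): the α-silyl radical can reach C2 only on the α face of the C1 oxygen, which sets quaternary C2 (CH2 α, CH3 β) in a cis-fused oxasilolane, and loss of HI from the tertiary iodide leaves the C3=C4 alkene (an exocyclic isomer, if formed, converges in step 11).

Step 10
Reactants: 16 the tricyclic siloxane
Product: 17 2α-(hydroxymethyl)-2β,3,6-trimethyl-1β-[(trimethylsilyl)methyl]-1,2,4a,7,8,8a-hexahydronaphthalen-1α-ol (4aβ-H,8aβ-H)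
Conditions: H2O2 (30%), KF, KHCO3, THF/MeOH, 40 °C
Reagents that add atoms: hydrogen peroxide, OO
Why: Tamao–Fleming oxidation turns the C–Si bond into C–OH with retention and frees the tertiary alcohol, giving a 1,3-diol with both hydroxyls on the α face.

Step 11
Reactants: 17 the unsaturated diol
Product: 18 2α-(hydroxymethyl)-2β,3β,6-trimethyl-1β-[(trimethylsilyl)methyl]-1,2,3,4,4a,7,8,8a-octahydronaphthalen-1α-ol (4aβ-H,8aβ-H)
Conditions: H2 (50 atm), [Rh(nbd)(dppb)]BF4 (5 mol%), CH2Cl2, rt
Reagents that add atoms: none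
Why: Hydroxyl-directed homogeneous hydrogenation: the cationic rhodium catalyst bound to the α-face hydroxyls should deliver H2 to the α face of the homoallylic C3=C4 bond and so set C3 (H α, CH3 β), while the remote ring-A alkene has no nearby directing group.

Step 12
Reactants: 18 the saturated diol
Product: 19 2β,3β,6-trimethyl-2α-{[(1-phenyl-1H-tetrazol-5-yl)sulfanyl]methyl}-1β-[(trimethylsilyl)methyl]-1,2,3,4,4a,7,8,8a-octahydronaphthalen-1α-ol (4aβ-H,8aβ-H)
Conditions: 1-phenyl-1H-tetrazole-5-thiol, PPh3, DIAD, THF, 0 °C → rt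
Reagents that add atoms: 1-phenyl-1H-tetrazole-5-thiol, Sc1nnnn1-c1ccccc1
Why: Mitsunobu thioetherification is selective for the primary hydroxyl, the tertiary alcohol being inert.

Step 13
Reactants: 19 the sulfide
Product: 20 2β,3β,6-trimethyl-2α-{[(1-phenyl-1H-tetrazol-5-yl)sulfonyl]methyl}-1β-[(trimethylsilyl)methyl]-1,2,3,4,4a,7,8,8a-octahydronaphthalen-1α-ol (4aβ-H,8aβ-H)
Conditions: (NH4)6Mo7O24·4H2O (10 mol%), H2O2 (30%), EtOH, 0 °C → rt
Reagents that add atoms: hydrogen peroxide, OO
Why: Molybdate-catalysed sulfide-to-sulfone oxidation is the usual entry to tetrazolyl sulfones and should spare the isolated trisubstituted alkene.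

Step 14
Reactants: 20 the sulfone alcohol
Product: 21 trimethylsilyl ether of 20 (1α-OSiMe3)
Conditions: 1-(trimethylsilyl)imidazole, CH2Cl2, rt
Reagents that add atoms: 1-(trimethylsilyl)imidazole, C[Si](C)(C)n1ccnc1
Why: Silylation masks the tertiary hydroxyl, whose alkoxide could otherwise attack the tetrazole (Smiles-type transfer) or start a premature Peterson elimination.

Step 15
Reactants: 22 geranyl acetate
Product: 23 (2E)-3-methyl-6-oxohex-2-en-1-yl acetate
Conditions: O3 (1.0 equiv), pyridine, CH2Cl2, −78 °C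
Reagents that add atoms: ozone, [O-][O+]=O
Why: Chemoselective ozonolysis: the electron-rich 6,7-double bond is cleaved in preference to the one deactivated by the allylic acetate, and pyridine converts the carbonyl oxide directly into the aldehyde.

Step 16
Reactants: 23 (2E)-3-methyl-6-oxohex-2-en-1-yl acetate
Product: 24 (2E,6S,7R)-6-hydroxy-3,7-dimethylnona-2,8-dien-1-yl acetate
Conditions: (E)-but-2-ene, KOt-Bu, n-BuLi, THF, −78 → −45 °C; (+)-Ipc2BOMe [from (−)-α-pinene], BF3·OEt2, −78 °C; then 23; ethanolamine work-up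
Reagents that add atoms: (E)-but-2-ene (delivered as its crotyldiisopinocampheylborane), C/C=C/C
Why: Brown crotylboration through a chair transition state: the (E)-crotyl geometry gives the anti product and the isopinocampheyl groups from (−)-α-pinene direct attack to the Re face of the aldehyde, setting (6S,7R).

Step 17
Reactants: 24 the homoallylic alcohol
Product: 25 (2E,6S,7R)-6-(methanesulfonyloxy)-3,7-dimethylnona-2,8-dien-1-yl acetate
Conditions: MsCl, Et3N, CH2Cl2, 0 °C
Reagents that add atoms: methanesulfonyl chloride, CS(=O)(=O)Cl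
Why: Sulfonylation activates the secondary carbinol for the later SN2 ring closure and prevents it from opening the epoxide made in step 19.

Step 18
Reactants: 25 the mesylate acetate
Product: 26 (3R,4S,7E)-9-hydroxy-3,7-dimethylnona-1,7-dien-4-yl methanesulfonate
Conditions: K2CO3 (cat.), MeOH, 0 °C
Reagents that add atoms: none
Why: Transesterification removes the acetate under conditions too mild to displace or eliminate the secondary mesylate.

Step 19
Reactants: 26 the allylic alcohol
Product: 27 {(2R,3R)-3-[(3S,4R)-3-(methanesulfonyloxy)-4-methylhex-5-en-1-yl]-3-methyloxiran-2-yl}methanol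
Conditions: Ti(OiPr)4 (10 mol%), D-(−)-diethyl tartrate (12 mol%), t-BuOOH, 4 Å MS, CH2Cl2, −20 °C
Reagents that add atoms: tert-butyl hydroperoxide, CC(C)(C)OO
Why: Sharpless asymmetric epoxidation of the (E)-trisubstituted allylic alcohol under reagent control: the D-tartrate ligand should give the (2R,3R)-epoxide and the isolated vinyl group is not touched.

Step 20
Reactants: 27 the epoxy alcohol
Product: 28 (2R,3S,6S,7R)-3-hydroperoxy-1,2-dihydroxy-3,7-dimethylnon-8-en-6-yl methanesulfonate
Conditions: H2O2 (anhydrous, in Et2O), H3PMo12O40 (5 mol%), 0 °C → rt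
Reagents that add atoms: hydrogen peroxide, OO
Why: Acid-catalysed perhydrolysis of the epoxide: H2O2 attacks the tertiary epoxide carbon anti to the leaving oxygen (inversion), which creates the quaternary C–OOH centre with defined configuration.

Step 21
Reactants: 28 the hydroperoxy mesylate
Product: 29 (1R)-1-{(3S,6R)-6-[(2R)-but-3-en-2-yl]-3-methyl-1,2-dioxan-3-yl}ethane-1,2-diol
Conditions: Cs2CO3, DMF, 0 °C → rt
Reagents that add atoms: none
Why: Intramolecular alkylation of the hydroperoxide (6-exo-tet SN2): the weakly basic peroxy anion displaces the mesylate with inversion, so C6′ becomes R and the two large ring substituents end cis.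

Step 22
Reactants: 29 the vinyl dioxane diol
Product: 30 (2S)-2-{(3R,6S)-6-[(1R)-1,2-dihydroxyethyl]-6-methyl-1,2-dioxan-3-yl}propanal
Conditions: O3, pyridine, CH2Cl2, −78 °C
Reagents that add atoms: ozone, [O-][O+]=O
Why: Ozonolysis of the only alkene converts the vinyl group into the aldehyde; the dialkyl peroxide and the diol are inert to ozone and no reducing work-up is needed.

Step 23
Reactants: 30 the aldehyde
Product: 31 (2S)-2-{(3R,6S)-6-[(1R)-1,2-dihydroxyethyl]-6-methyl-1,2-dioxan-3-yl}propanoic acid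
Conditions: NaClO2, NaH2PO4, 2-methylbut-2-ene, t-BuOH/H2O, 0 °C
Reagents that add atoms: sodium chlorite, [Na+].[O-]Cl=O
Why: Pinnick oxidation runs at weakly acidic pH, so the α-stereocentre should not epimerise and the β-peroxide should not be eliminated.

Step 24
Reactants: 31 the acid
Product: 32 methyl (2S)-2-{(3R,6S)-6-[(1R)-1,2-dihydroxyethyl]-6-methyl-1,2-dioxan-3-yl}propanoate
Conditions: Me3SiCHN2, toluene/MeOH, 0 °C
Reagents that add atoms: (trimethylsilyl)diazomethane, C[Si](C)(C)C=[N+]=[N-]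
Why: Neutral O-methylation of the carboxylic acid avoids base.

Step 25
Reactants: 32 the diol ester
Product: 33 methyl (2S)-2-[(3R,6S)-6-formyl-6-methyl-1,2-dioxan-3-yl]propanoate
Conditions: NaIO4, THF/H2O (pH 7), 0 °C
Reagents that add atoms: none
Why: Glycol cleavage removes the extra carbon and leaves the non-enolisable α-peroxy aldehyde; periodate does not attack the peroxide.

Step 26
Reactants: 21 the silylated sulfone; 33 the dioxane aldehyde
Product: 34 methyl (2S)-2-[(3R,6S)-6-methyl-6-{(E)-2-[2β,3β,6-trimethyl-1β-[(trimethylsilyl)methyl]-1α-[(trimethylsilyl)oxy]-1,2,3,4,4a,7,8,8a-octahydronaphthalen-2α-yl]ethenyl}-1,2-dioxan-3-yl]propanoate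
Conditions: KN(SiMe3)2, THF, −78 °C; then 33, −78 °C → rt
Reagents that add atoms: none
Why: Julia–Kocienski olefination: the metalated tetrazolyl sulfone adds to the non-enolisable aldehyde and Smiles rearrangement with loss of SO2 and tetrazolone gives the Ca=Cb alkene (E expected; the geometry is irrelevant).

Step 27
Reactants: 34 the alkene
Product: 35 methyl (2S)-2-[(3R,6R)-6-methyl-6-{2-[2β,3β,6-trimethyl-1β-[(trimethylsilyl)methyl]-1α-[(trimethylsilyl)oxy]-1,2,3,4,4a,7,8,8a-octahydronaphthalen-2α-yl]ethyl}-1,2-dioxan-3-yl]propanoate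
Conditions: 2-nitrobenzenesulfonyl hydrazide, Et3N, CH2Cl2, rt, repeated charges
Reagents that add atoms: none
Why: Diimide reduction transfers H2 concertedly to the 1,2-disubstituted alkene in preference to the trisubstituted ring alkene and cannot cleave the O–O bond.

Step 28
Reactants: 35 the saturated bis-silyl compound
Product: 37 methyl (2S)-2-[(3R,6R)-6-methyl-6-{2-[(2R,3S,4aR,8aS)-2,3,6-trimethyl-1-methylidene-1,2,3,4,4a,7,8,8a-octahydronaphthalen-2-yl]ethyl}-1,2-dioxan-3-yl]propanoate, via tertiary alcohol 36 (not isolated)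
Conditions: HF·pyridine, THF, 0 °C → rt
Reagents that add atoms: none
Why: Acid removes the silyl ether and the freed β-hydroxysilane undergoes Peterson elimination, which can place the double bond only between C1 and the silyl-bearing carbon and so gives the exocyclic methylene.

**Compound list**

In the SMILES of 7 and 8 the flag |&1:2,8| marks the pair of fusion stereocentres as racemic.

1 | 3-methylcyclohex-2-en-1-one | CC1=CC(=O)CCC1 | starting material
2 | 3-methylcyclohex-2-en-1-one p-toluenesulfonylhydrazone | Cc1ccc(cc1)S(=O)(=O)NN=C1C=C(C)CCC1 | intermediate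
3 | (5-methylcyclohexa-1,5-dien-1-yl)lithium | [Li]C1=CCCC(C)=C1 | intermediate
4 | 1-methylcyclohexa-1,3-diene | CC1=CC=CCC1 | intermediate
5 | trichloroacetyl chloride | O=C(Cl)C(Cl)(Cl)Cl | starting material
6 | dichloroketene | O=C=C(Cl)Cl | intermediate
7 | rac-cis-8,8-dichloro-3-methylbicyclo[4.2.0]oct-2-en-7-one | O=C1[C@H]2CCC(C)=C[C@H]2C1(Cl)Cl |&1:2,8| | intermediate
8 | rac-cis-3-methylbicyclo[4.2.0]oct-2-en-7-one | O=C1[C@H]2CCC(C)=C[C@H]2C1 |&1:2,8| | intermediate
9 | (1R,6S)-3-methylbicyclo[4.2.0]oct-2-en-7-one | O=C1[C@H]2CCC(C)=C[C@H]2C1 | intermediate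
10 | but-2-yne | CC#CC | starting material
11 | (4aR,8aS)-2,3,6-trimethyl-4a,7,8,8a-tetrahydronaphthalen-1(4H)-one | O=C1[C@H]2CCC(C)=C[C@H]2CC(C)=C1C | intermediate
12 | lithium 2,3,6-trimethyl-1β-[(trimethylsilyl)methyl]-1,4,4a,7,8,8a-hexahydronaphthalen-1α-olate (4aβ-H,8aβ-H) | C[Si](C)(C)C[C@]1([O-])[C@H]2CCC(C)=C[C@H]2CC(C)=C1C.[Li+] | intermediate
13 | 1α-{[(bromomethyl)dimethylsilyl]oxy}-2,3,6-trimethyl-1β-[(trimethylsilyl)methyl]-1,4,4a,7,8,8a-hexahydronaphthalene (4aβ-H,8aβ-H) | C[Si](C)(C)C[C@]1(O[Si](C)(C)CBr)[C@H]2CCC(C)=C[C@H]2CC(C)=C1C | intermediate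
14 | 1α-{[(iodomethyl)dimethylsilyl]oxy}-2,3,6-trimethyl-1β-[(trimethylsilyl)methyl]-1,4,4a,7,8,8a-hexahydronaphthalene (4aβ-H,8aβ-H) | C[Si](C)(C)C[C@]1(O[Si](C)(C)CI)[C@H]2CCC(C)=C[C@H]2CC(C)=C1C | intermediate
15 | tricyclic siloxane with 3-iodo-2β,3,6-trimethyl substitution (C1–O–SiMe2–CH2–C2 ring on the α face; 1β-CH2SiMe3; C3 configuration immaterial) | C[Si](C)(C)C[C@@]12O[Si](C)(C)C[C@]1(C)C(C)(I)C[C@@H]3C=C(C)CC[C@H]23 | intermediate
16 | tricyclic siloxane (C1–O–SiMe2–CH2–C2 ring on the α face; 2β,3,6-trimethyl; 1β-CH2SiMe3; C3=C4 and C5=C6; 4aβ-H,8aβ-H) | C[Si](C)(C)C[C@@]12O[Si](C)(C)C[C@]1(C)C(C)=C[C@@H]3C=C(C)CC[C@H]23 | intermediate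
17 | 2α-(hydroxymethyl)-2β,3,6-trimethyl-1β-[(trimethylsilyl)methyl]-1,2,4a,7,8,8a-hexahydronaphthalen-1α-ol (4aβ-H,8aβ-H) | C[Si](C)(C)C[C@]1(O)[C@H]2CCC(C)=C[C@H]2C=C(C)[C@@]1(C)CO | intermediate
18 | 2α-(hydroxymethyl)-2β,3β,6-trimethyl-1β-[(trimethylsilyl)methyl]-1,2,3,4,4a,7,8,8a-octahydronaphthalen-1α-ol (4aβ-H,8aβ-H) | C[Si](C)(C)C[C@]1(O)[C@H]2CCC(C)=C[C@H]2C[C@H](C)[C@@]1(C)CO | intermediate
19 | 2β,3β,6-trimethyl-2α-{[(1-phenyl-1H-tetrazol-5-yl)sulfanyl]methyl}-1β-[(trimethylsilyl)methyl]-1,2,3,4,4a,7,8,8a-octahydronaphthalen-1α-ol | C[Si](C)(C)C[C@]1(O)[C@H]2CCC(C)=C[C@H]2C[C@H](C)[C@@]1(C)CSc1nnnn1-c1ccccc1 | intermediate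
20 | 2β,3β,6-trimethyl-2α-{[(1-phenyl-1H-tetrazol-5-yl)sulfonyl]methyl}-1β-[(trimethylsilyl)methyl]-1,2,3,4,4a,7,8,8a-octahydronaphthalen-1α-ol | C[Si](C)(C)C[C@]1(O)[C@H]2CCC(C)=C[C@H]2C[C@H](C)[C@@]1(C)CS(=O)(=O)c1nnnn1-c1ccccc1 | intermediate
21 | 1α-trimethylsilyl ether of 20 | C[Si](C)(C)C[C@]1(O[Si](C)(C)C)[C@H]2CCC(C)=C[C@H]2C[C@H](C)[C@@]1(C)CS(=O)(=O)c1nnnn1-c1ccccc1 | intermediate
22 | geranyl acetate, (2E)-3,7-dimethylocta-2,6-dien-1-yl acetate | CC(=O)OC/C=C(\C)CCC=C(C)C | starting material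
23 | (2E)-3-methyl-6-oxohex-2-en-1-yl acetate | CC(=O)OC/C=C(\C)CCC=O | intermediate
24 | (2E,6S,7R)-6-hydroxy-3,7-dimethylnona-2,8-dien-1-yl acetate | CC(=O)OC/C=C(\C)CC[C@H](O)[C@H](C)C=C | intermediate
25 | (2E,6S,7R)-6-(methanesulfonyloxy)-3,7-dimethylnona-2,8-dien-1-yl acetate | CC(=O)OC/C=C(\C)CC[C@H](OS(C)(=O)=O)[C@H](C)C=C | intermediate
26 | (3R,4S,7E)-9-hydroxy-3,7-dimethylnona-1,7-dien-4-yl methanesulfonate | OC/C=C(\C)CC[C@H](OS(C)(=O)=O)[C@H](C)C=C | intermediate
27 | {(2R,3R)-3-[(3S,4R)-3-(methanesulfonyloxy)-4-methylhex-5-en-1-yl]-3-methyloxiran-2-yl}methanol | OC[C@H]1O[C@]1(C)CC[C@H](OS(C)(=O)=O)[C@H](C)C=C | intermediate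
28 | (2R,3S,6S,7R)-3-hydroperoxy-1,2-dihydroxy-3,7-dimethylnon-8-en-6-yl methanesulfonate | OC[C@@H](O)[C@@](C)(OO)CC[C@H](OS(C)(=O)=O)[C@H](C)C=C | intermediate
29 | (1R)-1-{(3S,6R)-6-[(2R)-but-3-en-2-yl]-3-methyl-1,2-dioxan-3-yl}ethane-1,2-diol | OC[C@@H](O)[C@]1(C)CC[C@H]([C@H](C)C=C)OO1 | intermediate
30 | (2S)-2-{(3R,6S)-6-[(1R)-1,2-dihydroxyethyl]-6-methyl-1,2-dioxan-3-yl}propanal | OC[C@@H](O)[C@]1(C)CC[C@H]([C@H](C)C=O)OO1 | intermediate
31 | (2S)-2-{(3R,6S)-6-[(1R)-1,2-dihydroxyethyl]-6-methyl-1,2-dioxan-3-yl}propanoic acid | OC[C@@H](O)[C@]1(C)CC[C@H]([C@H](C)C(=O)O)OO1 | intermediate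
32 | methyl (2S)-2-{(3R,6S)-6-[(1R)-1,2-dihydroxyethyl]-6-methyl-1,2-dioxan-3-yl}propanoate | OC[C@@H](O)[C@]1(C)CC[C@H]([C@H](C)C(=O)OC)OO1 | intermediate
33 | methyl (2S)-2-[(3R,6S)-6-formyl-6-methyl-1,2-dioxan-3-yl]propanoate | O=C[C@]1(C)CC[C@H]([C@H](C)C(=O)OC)OO1 | intermediate
34 | methyl (2S)-2-[(3R,6S)-6-methyl-6-{(E)-2-[2β,3β,6-trimethyl-1β-[(trimethylsilyl)methyl]-1α-[(trimethylsilyl)oxy]-1,2,3,4,4a,7,8,8a-octahydronaphthalen-2α-yl]ethenyl}-1,2-dioxan-3-yl]propanoate | C[Si](C)(C)C[C@]1(O[Si](C)(C)C)[C@H]2CCC(C)=C[C@H]2C[C@H](C)[C@@]1(C)/C=C/[C@]1(C)CC[C@H]([C@H](C)C(=O)OC)OO1 | intermediate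
35 | methyl (2S)-2-[(3R,6R)-6-methyl-6-{2-[2β,3β,6-trimethyl-1β-[(trimethylsilyl)methyl]-1α-[(trimethylsilyl)oxy]-1,2,3,4,4a,7,8,8a-octahydronaphthalen-2α-yl]ethyl}-1,2-dioxan-3-yl]propanoate | C[Si](C)(C)C[C@]1(O[Si](C)(C)C)[C@H]2CCC(C)=C[C@H]2C[C@H](C)[C@@]1(C)CC[C@]1(C)CC[C@H]([C@H](C)C(=O)OC)OO1 | intermediate
36 | methyl (2S)-2-[(3R,6R)-6-{2-[1α-hydroxy-2β,3β,6-trimethyl-1β-[(trimethylsilyl)methyl]-1,2,3,4,4a,7,8,8a-octahydronaphthalen-2α-yl]ethyl}-6-methyl-1,2-dioxan-3-yl]propanoate | C[Si](C)(C)C[C@]1(O)[C@H]2CCC(C)=C[C@H]2C[C@H](C)[C@@]1(C)CC[C@]1(C)CC[C@H]([C@H](C)C(=O)OC)OO1 | intermediate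
37 | methyl (2S)-2-[(3R,6R)-6-methyl-6-{2-[(2R,3S,4aR,8aS)-2,3,6-trimethyl-1-methylidene-1,2,3,4,4a,7,8,8a-octahydronaphthalen-2-yl]ethyl}-1,2-dioxan-3-yl]propanoate (CNP0144520.2) | C=C1[C@H]2CCC(C)=C[C@H]2C[C@H](C)[C@@]1(C)CC[C@]1(C)CC[C@H]([C@H](C)C(=O)OC)OO1 | target

**Step count and risks**

Total: 28 steps. Longest linear sequence: 17 steps (steps 1–14, then 26–28). The dioxane branch (steps 15–25) has 11 steps.

Steps most likely to fail:

1. Step 6 (Proposed new method). What may go wrong: β-carbon elimination at the ring-fusion carbon (cleavage of C1–C8a), decarbonylation, or alkyne oligomerisation outrunning insertion. The fallback uses known reactions, sets out from 9 and returns at 11. The kinetic lithium enolate of 9 (LiN(i-Pr)2, −78 °C; only the methylene α-carbon can be deprotonated) is C-acetylated with 1-acetylimidazole to cis-8-acetyl-3-methylbicyclo[4.2.0]oct-2-en-7-one F1. NaOMe in MeOH opens this strained β-diketone by retro-Claisen cleavage to methyl cis-4-methyl-2-(2-oxopropyl)cyclohex-3-ene-1-carboxylate F2. Me2AlSEt converts the ester into S-ethyl cis-4-methyl-2-(2-oxopropyl)cyclohex-3-ene-1-carbothioate F3. Fukuyama coupling with EtZnI and PdCl2(PPh3)2 gives 1-[cis-4-methyl-2-(2-oxopropyl)cyclohex-3-en-1-yl]propan-1-one F4, and intramolecular aldol condensation (pyrrolidine, AcOH) closes ring B to 11. The stereocentre next to the acyl group must be watched for epimerisation in this sequence.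

2. Step 9. What may go wrong: 6-endo closure competing with the 5-exo mode, a short radical chain on the hindered tetrasubstituted alkene, or loss of the tether. The fallback sets out from 11 and returns at 18. Reductive alkylation (Li, NH3, t-BuOH 1 equiv, THF, −78 °C; then gaseous CH2O) gives 2α-(hydroxymethyl)-2β,3β,6-trimethyl-3,4,4a,7,8,8a-hexahydronaphthalen-1(2H)-one F5. Here C3 and C2 are set under substrate control only, so epimers would have to be separated by chromatography. Excess Me3SiCH2Li with CeCl3 then adds to the ketone from the β face to give 18.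

3. Step 27. What may go wrong: slow saturation of an alkene flanked by two quaternary carbons, with competing reduction of the ring-A double bond. The fallback sets out from 18 and returns at 35; it reaches the strained cis-alkene, which diimide should reduce much faster. I2, PPh3 and imidazole give 2α-(iodomethyl)-2β,3β,6-trimethyl-1β-[(trimethylsilyl)methyl]-1,2,3,4,4a,7,8,8a-octahydronaphthalen-1α-ol F6. 1-(Trimethylsilyl)imidazole gives its 1α-trimethylsilyl ether F7. PPh3 at 110 °C gives the triphenylphosphonium iodide F8. NaN(SiMe3)2 followed by 33 gives, by Wittig olefination, the (Z)-isomer of 34 F9, and diimide then gives 35.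

**Further compounds**

F1 | step 6 | cis-8-acetyl-3-methylbicyclo[4.2.0]oct-2-en-7-one (from 9; C8 epimers) | CC(=O)C1C(=O)[C@H]2CCC(C)=C[C@H]21
F2 | step 6 | methyl cis-4-methyl-2-(2-oxopropyl)cyclohex-3-ene-1-carboxylate | COC(=O)[C@H]1CCC(C)=C[C@H]1CC(C)=O
F3 | step 6 | S-ethyl cis-4-methyl-2-(2-oxopropyl)cyclohex-3-ene-1-carbothioate | CCSC(=O)[C@H]1CCC(C)=C[C@H]1CC(C)=O
F4 | step 6 | 1-[cis-4-methyl-2-(2-oxopropyl)cyclohex-3-en-1-yl]propan-1-one | CCC(=O)[C@H]1CCC(C)=C[C@H]1CC(C)=O
F5 | step 9 | 2α-(hydroxymethyl)-2β,3β,6-trimethyl-3,4,4a,7,8,8a-hexahydronaphthalen-1(2H)-one (4aβ-H,8aβ-H) | O=C1[C@H]2CCC(C)=C[C@H]2C[C@H](C)[C@@]1(C)CO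
F6 | step 27 | 2α-(iodomethyl)-2β,3β,6-trimethyl-1β-[(trimethylsilyl)methyl]-1,2,3,4,4a,7,8,8a-octahydronaphthalen-1α-ol | C[Si](C)(C)C[C@]1(O)[C@H]2CCC(C)=C[C@H]2C[C@H](C)[C@@]1(C)CI
F7 | step 27 | 1α-trimethylsilyl ether of F6 | C[Si](C)(C)C[C@]1(O[Si](C)(C)C)[C@H]2CCC(C)=C[C@H]2C[C@H](C)[C@@]1(C)CI
F8 | step 27 | {[2β,3β,6-trimethyl-1β-[(trimethylsilyl)methyl]-1α-[(trimethylsilyl)oxy]-1,2,3,4,4a,7,8,8a-octahydronaphthalen-2α-yl]methyl}triphenylphosphonium iodide | C[Si](C)(C)C[C@]1(O[Si](C)(C)C)[C@H]2CCC(C)=C[C@H]2C[C@H](C)[C@@]1(C)C[P+](c1ccccc1)(c1ccccc1)c1ccccc1.[I-]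
F9 | step 27 | (Z)-isomer of 34 | C[Si](C)(C)C[C@]1(O[Si](C)(C)C)[C@H]2CCC(C)=C[C@H]2C[C@H](C)[C@@]1(C)/C=C\[C@]1(C)CC[C@H]([C@H](C)C(=O)OC)OO1
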